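## Retrosynthetic overview

1. Target ⇒ open the hemiaminal to a benzyl ketone plus primary amide, then cut the aryl–CH2 bond. The last step is a photostimulated radical (SRN1) coupling of an aryl radical with a methyl-ketone enolate that closes the 13-membered paracyclophane; the lactam then closes by itself.
2. That precursor (tricyclic aryl iodide with a 2-acetonyl β-keto amide side chain) ⇒ tricyclic methyl ester + acetonitrile + chloroacetone.
3. Tricyclic ester ⇒ intramolecular Diels–Alder reaction of a triene and a γ-aryloxy enoate hung on ring A (rings B and C together).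
4. Diels–Alder precursor ⇒ ring-A ester aldehyde: triene by three olefinations; side arm by Nozaki–Hiyama–Kishi coupling and Mitsunobu etherification with 4-iodophenol.
5. Ring A ⇒ Diels–Alder reaction of citraconic anhydride with (E)-2-methylpenta-1,3-diene, hydrogenation, catalytic kinetic resolution, epimerisation. Ring order: A, then B + C, then macrocycle + lactam.

Assumption: (DHQD)2AQN is written as the cinchona catalyst that consumes the (3aR,5R,7S,7aS) enantiomer of the racemic hydrogenated anhydride; if the sense is opposite, its pseudo-enantiomer (DHQ)2AQN is used with no other change.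

Locants: ring-A compounds are numbered as cyclohexanes. Tricyclic compounds use fluorene numbering (C1 acyl, C2 methyl/vinyl, C4b angular methyl, C9 aryloxy); β is the face of the C4b methyl.

## Route

Step 1
Reactants: 1 citraconic anhydride; 2 (3E)-2-methylpenta-1,3-diene
Product: 3 racemic cis-fused anhydride rac-(3aR*,7S*,7aS*)-3a,5,7-trimethyl-3a,4,7,7a-tetrahydro-2-benzofuran-1,3-dione
Conditions: toluene, BHT (cat.), 110 °C, sealed tube; minor regioisomer removed by crystallisation
Reagents that add atoms: none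
Why: Thermal Diels–Alder reaction in which the methyl-bearing dienophile carbon bonds to the unsubstituted CH2 terminus of the diene (steric and orbital-coefficient preference) and the endo transition state places the C7 methyl cis to the anhydride, so C3a, C7a and C7 are set relative to one another (racemic).

Step 2
Reactants: 3 racemic Diels–Alder anhydride
Product: 4 racemic rac-(3aR*,5R*,7S*,7aS*)-3a,5,7-trimethylhexahydro-2-benzofuran-1,3-dione
Conditions: H2 (4 atm), PtO2, EtOAc, rt
Reagents that add atoms: none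
Why: Heterogeneous syn-hydrogenation on the convex face of the cis-fused bicycle (the face away from the anhydride ring) delivers H to C5 from that face, so the C5 methyl ends cis to the anhydride and to the C7 methyl.

Step 3
Reactants: 4 racemic saturated anhydride
Product: 5 (1R,2S,3S,5R)-2-(methoxycarbonyl)-1,3,5-trimethylcyclohexane-1-carboxylic acid
Conditions: (DHQD)2AQN (20 mol %), MeOH (0.6 equiv), Et2O, −30 °C; acid–base extraction
Reagents that add atoms: methanol, CO
Why: Cinchona-alkaloid-catalysed methanolysis of a cyclic anhydride run as a kinetic resolution: only in the (3aR,5R,7S,7aS) enantiomer is the carbonyl preferred by the catalyst also the unhindered one (next to the CH, not the quaternary carbon), so this enantiomer alone is opened, regioselectively, and the mirror-image anhydride is washed out unchanged.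

Step 4
Reactants: 5 cis half-ester
Product: 6 (1R,2R,3S,5R)-2-(methoxycarbonyl)-1,3,5-trimethylcyclohexane-1-carboxylic acid
Conditions: NaOMe (3 equiv), MeOH, 65 °C; then 1 M HCl
Reagents that add atoms: none
Why: Enolisation α to the ester under thermodynamic control (epimerisation) moves the CO2Me group from axial to equatorial, trans to the neighbouring carboxylate, while the non-enolisable C1, C3 and C5 stay untouched; the minor cis isomer is recycled.

Step 5
Reactants: 6 trans half-ester
Product: 7 methyl (1R,2R,4R,6S)-2-(hydroxymethyl)-2,4,6-trimethylcyclohexane-1-carboxylate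
Conditions: BH3·SMe2, THF, 0 °C to rt; then H2O
Reagents that add atoms: none
Why: Borane reduces the carboxylic acid chemoselectively in the presence of the methyl ester (acyloxyborane pathway) and touches no stereocentre.

Step 6
Reactants: 7 hydroxy ester
Product: 8 methyl (1R,2R,4R,6S)-2-formyl-2,4,6-trimethylcyclohexane-1-carboxylate
Conditions: Dess–Martin periodinane, CH2Cl2, rt
Reagents that add atoms: none
Why: Dess–Martin oxidation of the neopentyl primary alcohol gives the non-enolisable aldehyde without epimerising C1.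

Step 7
Reactants: 8 formyl ester
Product: 10 methyl (1R,2S,4R,6S)-2,4,6-trimethyl-2-[(1E)-2-methyl-3-oxoprop-1-en-1-yl]cyclohexane-1-carboxylate, via N-tert-butyl azadiene 9 (not isolated)
Conditions: N-tert-butyl-2-(triethylsilyl)propan-1-imine, sBuLi, THF, −78 to 0 °C; then CF3CO2H, H2O, 0 °C
Reagents that add atoms: N-tert-butyl-2-(triethylsilyl)propan-1-imine, CC(C=NC(C)(C)C)[Si](CC)(CC)CC; water, O
Why: Corey–Peterson (α-silyl aldimine) olefination in which the lithiated silyl imine adds to the hindered aldehyde faster than to the ester, Peterson elimination gives the azadiene, and acid both equilibrates it to the E isomer and hydrolyses it, so the E-trisubstituted enal forms without the over-homologation a formyl ylide would give.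

Step 8
Reactants: 10 enal
Product: 11 methyl (1R,2S,4R,6S)-2-[(1E,3E)-2,4-dimethyl-5-oxopenta-1,3-dien-1-yl]-2,4,6-trimethylcyclohexane-1-carboxylate
Conditions: Ph3P=C(CH3)CHO (1.3 equiv), toluene, 90 °C
Reagents that add atoms: 2-(triphenylphosphoranylidene)propanal, CC(C=O)=P(c1ccccc1)(c1ccccc1)c1ccccc1
Why: Wittig reaction with the stabilised formyl ylide gives the second E-trisubstituted alkene, and because the enal 10 is more electrophilic than the dienal product the homologation stops after one unit.

Step 9
Reactants: 11 dienal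
Product: 12 methyl (1R,2S,4R,6S)-2-[(1E,3E)-2,4-dimethylhexa-1,3,5-trien-1-yl]-2,4,6-trimethylcyclohexane-1-carboxylate
Conditions: Ph3PCH3Br, KOtBu, THF, 0 °C
Reagents that add atoms: methyltriphenylphosphonium bromide, C[P+](c1ccccc1)(c1ccccc1)c1ccccc1.[Br-]
Why: Wittig methylenation of the dienal completes the all-E triene, the hindered ester being inert to the ylide at 0 °C.

Step 10
Reactants: 12 triene ester
Product: 13 (1R,2S,4R,6S)-2-[(1E,3E)-2,4-dimethylhexa-1,3,5-trien-1-yl]-2,4,6-trimethylcyclohexane-1-carbaldehyde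
Conditions: iBu2AlH (1.05 equiv), CH2Cl2, −78 °C; KNaC4H4O6 (aq)
Reagents that add atoms: none
Why: Partial reduction of the hindered methyl ester with iBu2AlH at −78 °C stops at the tetrahedral aluminium hemiacetal, which gives the aldehyde on work-up without epimerising the α-carbon.

Step 11
Reactants: 13 triene aldehyde; 14 methyl (2E)-3-iodoprop-2-enoate
Product: 15 methyl (2E,4R)-4-hydroxy-4-{(1R,2S,4R,6S)-2-[(1E,3E)-2,4-dimethylhexa-1,3,5-trien-1-yl]-2,4,6-trimethylcyclohexyl}but-2-enoate
Conditions: CrCl2 (4 equiv), NiCl2 (2 mol %), DMSO, rt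
Reagents that add atoms: none
Why: Nozaki–Hiyama–Kishi coupling in which the alkenylchromium reagent (E geometry retained) adds to the α-branched aldehyde in the Felkin–Anh sense (anti to the quaternary ring carbon), giving the 4R carbinol, the epimer needed for inversion in the next step.

Step 12
Reactants: 15 γ-hydroxy enoate; 16 4-iodophenol
Product: 17 methyl (2E,4S)-4-(4-iodophenoxy)-4-{(1R,2S,4R,6S)-2-[(1E,3E)-2,4-dimethylhexa-1,3,5-trien-1-yl]-2,4,6-trimethylcyclohexyl}but-2-enoate
Conditions: PPh3, DIAD, toluene, 0 °C to rt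
Reagents that add atoms: none
Why: Mitsunobu etherification of the allylic alcohol with the phenol (pKa about 9) proceeds by SN2 with inversion, giving the 4S aryl ether with the configuration the target needs at the carbon that becomes C9.

Step 13
Reactants: 17 triene enoate aryl ether
Product: 18 methyl 2β-ethenyl-9β-(4-iodophenoxy)-2α,4,4bβ,6α,8α-pentamethyl-2,4a,4b,5,6,7,8,8a,9,9a-decahydro-1H-fluorene-1β-carboxylate (H-4a α, H-8a α, H-9a β)
Conditions: Me2AlCl (1.5 equiv), CH2Cl2, −40 to 0 °C
Reagents that add atoms: none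
Why: Lewis-acid-promoted intramolecular Diels–Alder reaction through the ester-endo, tether-anti transition state forms rings B and C trans-fused: the E-enoate sets H-9a trans to H-1, the E,E-diene puts the vinyl group at C2 cis to C4b, and the 9-aryloxy group, staying pseudo-equatorial and anti to the new C9a–C1 bond, selects the diene face (four new stereocentres).

Step 14
Reactants: 18 tricyclic ester
Product: 19 3-oxo-3-(tricyclic fluoren-1β-yl)propanenitrile (tricycle as in 18)
Conditions: CH3CN, LiN(iPr)2 (3 equiv), THF, −78 to 0 °C; then 1 M HCl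
Reagents that add atoms: acetonitrile, CC#N
Why: Claisen-type acylation of lithioacetonitrile by the methyl ester gives the β-ketonitrile, whose immediate deprotonation protects C1 (acyl group already equatorial) from epimerisation.

Step 15
Reactants: 19 β-ketonitrile
Product: 20 3-oxo-3-(tricyclic fluoren-1β-yl)propanamide
Conditions: PtH(PMe2OH)(PMe2O)2H (2 mol %), EtOH/H2O, 80 °C
Reagents that add atoms: water, O
Why: Platinum-catalysed neutral nitrile hydration (Ghaffar–Parkins catalyst) gives the primary amide without touching the aryl iodide, the alkenes or the β-dicarbonyl unit.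

Step 16
Reactants: 20 β-keto amide; 21 chloroacetone
Product: 22 4-oxo-2-[(tricyclic fluoren-1β-yl)carbonyl]pentanamide (C2 epimers; in equilibrium with its 5-hydroxy-5-methyl lactam ring tautomer)
Conditions: K2CO3, acetone, rt
Reagents that add atoms: none
Why: C-alkylation of the β-keto amide enolate with the α-chloroketone (SN2) installs the acetonyl group; the new stereocentre is enolisable and is set later under thermodynamic control.

Step 17
Reactants: 22 acetonyl β-keto amide aryl iodide
Product: 24 CNP0450261.1 (target), via macrocyclic diketo amide 23 (not isolated)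
Conditions: KOtBu (6 equiv), liquid NH3, −33 °C, hν (350 nm), 0.5 mM; then NH4Cl, warm to rt
Reagents that add atoms: none
Why: Proposed new method: under irradiation the terminal ketone enolate of the polyanion (the β-dicarbonyl enolate and the amide anion stay spectators and block aldol closure) transfers an electron to the aryl iodide, iodide leaves, and the aryl σ-radical, which points along the ring axis and finds no hydrogen donor in liquid ammonia, couples at near diffusion-controlled rate with the enolate CH2 held over the β-face, the strongly exothermic coupling paying for the strain of the 13-membered paracyclophane (radical-nucleophilic aromatic substitution, SRN1; closest known types are intramolecular SRN1 ring closures of ketone enolates onto aryl halides and terminal arylation of β-dicarbonyl dianions); on work-up the primary amide adds to the new benzyl ketone to give the hemiaminal, with lactam C3 (epimerisable) and C5 set thermodynamically, their ring substituents cis as the macrocycle demands.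

## Compound list

1 | citraconic anhydride (3-methylfuran-2,5-dione) | CC1=CC(=O)OC1=O | starting material
2 | (3E)-2-methylpenta-1,3-diene | C=C(C)/C=C/C | starting material
3 | rac-(3aR*,7S*,7aS*)-3a,5,7-trimethyl-3a,4,7,7a-tetrahydro-2-benzofuran-1,3-dione (cis ring fusion, 7-methyl cis to the anhydride; racemic, one enantiomer drawn) | O=C2[C@H]1[C@@H](C)C=C(C)C[C@]1(C(=O)O2)C | intermediate
4 | rac-(3aR*,5R*,7S*,7aS*)-3a,5,7-trimethylhexahydro-2-benzofuran-1,3-dione (5- and 7-methyl cis to the anhydride; racemic, reacting enantiomer drawn) | O=C2[C@H]1[C@@H](C)C[C@@H](C)C[C@]1(C(=O)O2)C | intermediate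
5 | (1R,2S,3S,5R)-2-(methoxycarbonyl)-1,3,5-trimethylcyclohexane-1-carboxylic acid | COC(=O)[C@H]1[C@@H](C)C[C@@H](C)C[C@]1(C(=O)O)C | intermediate
6 | (1R,2R,3S,5R)-2-(methoxycarbonyl)-1,3,5-trimethylcyclohexane-1-carboxylic acid | COC(=O)[C@@H]1[C@@H](C)C[C@@H](C)C[C@]1(C(=O)O)C | intermediate
7 | methyl (1R,2R,4R,6S)-2-(hydroxymethyl)-2,4,6-trimethylcyclohexane-1-carboxylate | COC(=O)[C@@H]1[C@@H](C)C[C@@H](C)C[C@]1(CO)C | intermediate
8 | methyl (1R,2R,4R,6S)-2-formyl-2,4,6-trimethylcyclohexane-1-carboxylate | COC(=O)[C@@H]1[C@@H](C)C[C@@H](C)C[C@]1(C=O)C | intermediate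
9 | methyl (1R,2S,4R,6S)-2-[(1E)-3-(tert-butylimino)-2-methylprop-1-en-1-yl]-2,4,6-trimethylcyclohexane-1-carboxylate | COC(=O)[C@@H]1[C@@H](C)C[C@@H](C)C[C@]1(/C=C(\C)/C=N/C(C)(C)C)C | intermediate
10 | methyl (1R,2S,4R,6S)-2,4,6-trimethyl-2-[(1E)-2-methyl-3-oxoprop-1-en-1-yl]cyclohexane-1-carboxylate | COC(=O)[C@@H]1[C@@H](C)C[C@@H](C)C[C@]1(/C=C(\C)/C=O)C | intermediate
11 | methyl (1R,2S,4R,6S)-2-[(1E,3E)-2,4-dimethyl-5-oxopenta-1,3-dien-1-yl]-2,4,6-trimethylcyclohexane-1-carboxylate | COC(=O)[C@@H]1[C@@H](C)C[C@@H](C)C[C@]1(/C=C(\C)/C=C(\C)/C=O)C | intermediate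
12 | methyl (1R,2S,4R,6S)-2-[(1E,3E)-2,4-dimethylhexa-1,3,5-trien-1-yl]-2,4,6-trimethylcyclohexane-1-carboxylate | COC(=O)[C@@H]1[C@@H](C)C[C@@H](C)C[C@]1(/C=C(\C)/C=C(\C)/C=C)C | intermediate
13 | (1R,2S,4R,6S)-2-[(1E,3E)-2,4-dimethylhexa-1,3,5-trien-1-yl]-2,4,6-trimethylcyclohexane-1-carbaldehyde | O=C[C@@H]1[C@@H](C)C[C@@H](C)C[C@]1(/C=C(\C)/C=C(\C)/C=C)C | intermediate
14 | methyl (2E)-3-iodoprop-2-enoate | COC(=O)/C=C/I | starting material
15 | methyl (2E,4R)-4-hydroxy-4-{(1R,2S,4R,6S)-2-[(1E,3E)-2,4-dimethylhexa-1,3,5-trien-1-yl]-2,4,6-trimethylcyclohexyl}but-2-enoate | COC(=O)/C=C/[C@@H](O)[C@@H]1[C@@H](C)C[C@@H](C)C[C@]1(/C=C(\C)/C=C(\C)/C=C)C | intermediate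
16 | 4-iodophenol | Oc1ccc(I)cc1 | starting material
17 | methyl (2E,4S)-4-(4-iodophenoxy)-4-{(1R,2S,4R,6S)-2-[(1E,3E)-2,4-dimethylhexa-1,3,5-trien-1-yl]-2,4,6-trimethylcyclohexyl}but-2-enoate | COC(=O)/C=C/[C@H](Oc2ccc(I)cc2)[C@@H]1[C@@H](C)C[C@@H](C)C[C@]1(/C=C(\C)/C=C(\C)/C=C)C | intermediate
18 | methyl 2β-ethenyl-9β-(4-iodophenoxy)-2α,4,4bβ,6α,8α-pentamethyl-2,4a,4b,5,6,7,8,8a,9,9a-decahydro-1H-fluorene-1β-carboxylate (H-4a α, H-8a α, H-9a β; both ring fusions trans) | C=C[C@@]1(C)C=C(C)[C@@H]2[C@@H]([C@H]1C(=O)OC)[C@H](Oc3ccc(I)cc3)[C@@H]3[C@@H](C)C[C@@H](C)C[C@]32C | intermediate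
19 | 3-oxo-3-[tricycle of 18, attached at C1β]propanenitrile | C=C[C@@]1(C)C=C(C)[C@@H]2[C@@H]([C@H]1C(=O)CC#N)[C@H](Oc3ccc(I)cc3)[C@@H]3[C@@H](C)C[C@@H](C)C[C@]32C | intermediate
20 | 3-oxo-3-[tricycle of 18, attached at C1β]propanamide | C=C[C@@]1(C)C=C(C)[C@@H]2[C@@H]([C@H]1C(=O)CC(N)=O)[C@H](Oc3ccc(I)cc3)[C@@H]3[C@@H](C)C[C@@H](C)C[C@]32C | intermediate
21 | chloroacetone (1-chloropropan-2-one) | CC(=O)CCl | starting material
22 | 4-oxo-2-{[tricycle of 18, attached at C1β]carbonyl}pentanamide (C2 epimers, interconverting by enolisation; ring–chain tautomer with the 5-hydroxy-5-methyl lactam) | C=C[C@@]1(C)C=C(C)[C@@H]2[C@@H]([C@H]1C(=O)C(CC(C)=O)C(N)=O)[C@H](Oc3ccc(I)cc3)[C@@H]3[C@@H](C)C[C@@H](C)C[C@]32C | intermediate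
23 | open-chain form of the target: 13-membered paracyclophane with benzyl ketone, ring ketone and primary amide (hemiaminal not yet closed; side-chain stereocentre drawn as in the target) | C=C[C@@]1(C)C=C(C)[C@@H]2[C@@H]3[C@H](Oc4ccc(cc4)CC(=O)C[C@H](C(N)=O)C(=O)[C@H]31)[C@@H]1[C@@H](C)C[C@@H](C)C[C@]12C | intermediate
24 | CNP0450261.1: decahydrofluorene-fused 13-membered paracyclophane with a 3-acyl-5-hydroxy-pyrrolidin-2-one | C=C[C@@]1(C)C=C(C)[C@@H]2[C@@H]3[C@H](Oc4ccc(cc4)C[C@@]4(O)C[C@H](C(=O)N4)C(=O)[C@H]31)[C@@H]1[C@@H](C)C[C@@H](C)C[C@]12C | target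

## Totals and risk

Total step count: 17. Longest linear sequence: 17 steps (1 and 2 to 24).

**Step 17 (radical macrocyclisation).** Dangers: hydrodeiodination of the aryl radical, oligomers, a ring too strained to close. Fallback: sets out from 22 and comes back at 23 (and so 24). The radical chain is given up and the same aryl–CH2 bond is made by closed-shell palladium enolate arylation. Compound 22 is added slowly to Pd2(dba)3/XPhos and K3PO4 in dioxane at 90 °C (1 mM). Zerovalent palladium inserts into the C–I bond, the terminal potassium enolate binds, and reductive elimination gives 23, which closes to 24 on work-up. New compounds on this detour: none F0.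

**Step 13 (face selectivity of the cycloaddition with the extra angular methyl).** Fallback: sets out from 17 and comes back at 19. Substrate control is replaced by catalyst control through iminium organocatalysis.
- iBu2AlH (2.2 equiv, −78 °C) reduces the enoate of 17 to the allylic alcohol F1.
- MnO2 gives the (2E)-enal F2.
- (2S,5S)-5-Benzyl-2-tert-butyl-3-methylimidazolidin-4-one trifluoroacetate (20 mol %, MeCN/H2O, 0 °C; the catalyst enantiomer matched to the substrate is used) effects the endo-selective intramolecular Diels–Alder reaction to the tricyclic aldehyde F3.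
- LiCH2CN adds to give the β-hydroxy nitrile F4, and Dess–Martin oxidation gives the β-ketonitrile 19.

**Step 12 (Mitsunobu etherification of a hindered allylic alcohol; elimination may compete).** Fallback: sets out from 15 and comes back at 17. Inversion is separated from ether formation.
- Mitsunobu reaction with the far more acidic 4-nitrobenzoic acid (PPh3, DIAD) gives the inverted 4-nitrobenzoate F5.
- K2CO3/MeOH at 0 °C frees the (4S)-alcohol F6.
- Its sodium alkoxide (NaH, THF, 0 °C) is O-arylated with bis(4-iodophenyl)iodonium triflate with retention (ligand coupling at iodine), giving 17.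

Further compounds
F0 | step 17 | none | none
F1 | step 13 | (2E,4S)-4-(4-iodophenoxy)-4-{(1R,2S,4R,6S)-2-[(1E,3E)-2,4-dimethylhexa-1,3,5-trien-1-yl]-2,4,6-trimethylcyclohexyl}but-2-en-1-ol | OC/C=C/[C@H](Oc2ccc(I)cc2)[C@@H]1[C@@H](C)C[C@@H](C)C[C@]1(/C=C(\C)/C=C(\C)/C=C)C
F2 | step 13 | (2E,4S)-4-(4-iodophenoxy)-4-{(1R,2S,4R,6S)-2-[(1E,3E)-2,4-dimethylhexa-1,3,5-trien-1-yl]-2,4,6-trimethylcyclohexyl}but-2-enal | O=C/C=C/[C@H](Oc2ccc(I)cc2)[C@@H]1[C@@H](C)C[C@@H](C)C[C@]1(/C=C(\C)/C=C(\C)/C=C)C
F3 | step 13 | 2β-ethenyl-9β-(4-iodophenoxy)-2α,4,4bβ,6α,8α-pentamethyl-2,4a,4b,5,6,7,8,8a,9,9a-decahydro-1H-fluorene-1β-carbaldehyde (ring fusions as in 18) | C=C[C@@]1(C)C=C(C)[C@@H]2[C@@H]([C@H]1C=O)[C@H](Oc3ccc(I)cc3)[C@@H]3[C@@H](C)C[C@@H](C)C[C@]32C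
F4 | step 13 | 3-hydroxy-3-[tricycle of 18, attached at C1β]propanenitrile (carbinol epimers) | C=C[C@@]1(C)C=C(C)[C@@H]2[C@@H]([C@H]1C(O)CC#N)[C@H](Oc3ccc(I)cc3)[C@@H]3[C@@H](C)C[C@@H](C)C[C@]32C
F5 | step 12 | methyl (2E,4S)-4-[(4-nitrobenzoyl)oxy]-4-{(1R,2S,4R,6S)-2-[(1E,3E)-2,4-dimethylhexa-1,3,5-trien-1-yl]-2,4,6-trimethylcyclohexyl}but-2-enoate | COC(=O)/C=C/[C@H](OC(=O)c2ccc(cc2)[N+](=O)[O-])[C@@H]1[C@@H](C)C[C@@H](C)C[C@]1(/C=C(\C)/C=C(\C)/C=C)C
F6 | step 12 | methyl (2E,4S)-4-hydroxy-4-{(1R,2S,4R,6S)-2-[(1E,3E)-2,4-dimethylhexa-1,3,5-trien-1-yl]-2,4,6-trimethylcyclohexyl}but-2-enoate | COC(=O)/C=C/[C@H](O)[C@@H]1[C@@H](C)C[C@@H](C)C[C@]1(/C=C(\C)/C=C(\C)/C=C)C
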